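**Retrosynthetic overview**
1. C13–C14: the target 30 comes from the lithiated dithiane 27 (a masked isovaleryl anion) and the C1–C13 allylic bromide 23. The ketone is unveiled in the last step.
2. C5–C6: 23 comes from allylic bromide 12 (fragment A, C1–C5) and the geraniol-derived allylic sulfone 17 (fragment B, C6–C13), followed by Pd/hydride desulfonylation.
3. C3=C4: 12 comes from E-selective cross-metathesis of the homoallylic silyl ether 7 with methacrolein.
4. Key bond C1–C2: 6 comes from furan-3-carbaldehyde and an allylborane. This asymmetric carbonyl allylation joins the furan to the chain and sets the only stereocentre (S).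
5. Rings: no ring of the target is built, because the furan is carried intact from 1. The only ring closed is the temporary 1,3-dithiane (step 14), which is opened again in step 17.

Assumption and locants: the SMILES is read as S at the carbinol carbon and E at all three alkenes. In the text, C1 is the carbinol carbon, C14 is the ketone carbon and C17 is a chain-end methyl.

**Fragment A**

Step 1
Reactants: 1 furan-3-carbaldehyde; 2 allylmagnesium bromide; 3 (−)-B-methoxydiisopinocampheylborane (Ipc groups from (+)-α-pinene)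
Product: 6 (1S)-1-(furan-3-yl)but-3-en-1-ol, via B-allyldiisopinocampheylborane 4 (not isolated), via homoallylic diisopinocampheylborinate 5 (not isolated)
Conditions: 3 (1.3 equiv), 2 (1.25 equiv), Et2O, −78 °C → rt, 1 h; 1, −78 °C, 3 h; 3 M NaOH, 30% H2O2, 0 °C → rt
Reagents that add atoms: none
Why: Brown asymmetric carbonyl allylation, in which 4 delivers allyl through a closed chair transition state to the Si face of 1 (the sense known for aryl and alkenyl aldehydes), forming C1–C2 and setting the only stereocentre as S in about 92–96% ee.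

Step 2
Reactants: 6 (1S)-1-(furan-3-yl)but-3-en-1-ol
Product: 7 tert-butyl{[(1S)-1-(furan-3-yl)but-3-en-1-yl]oxy}dimethylsilane
Conditions: TBSCl, imidazole, DMF, rt
Reagents that add atoms: tert-butyldimethylsilyl chloride, CC(C)(C)[Si](C)(C)Cl
Why: Standard imidazole-promoted silylation masks the furyl carbinol as a base- and hydride-stable ether without touching the stereocentre.

Step 3
Reactants: 7 tert-butyl{[(1S)-1-(furan-3-yl)but-3-en-1-yl]oxy}dimethylsilane; 8 methacrolein
Product: 9 (2E,5S)-5-[(tert-butyldimethylsilyl)oxy]-5-(furan-3-yl)-2-methylpent-2-enal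
Conditions: 8 (5 equiv), second-generation Hoveyda–Grubbs catalyst RuCl2(H2IMes)(=CH-C6H4-2-O-i-Pr) (4 mol %), CH2Cl2, 40 °C
Reagents that add atoms: none
Why: Olefin cross-metathesis of a terminal alkene with an electron-poor 1,1-disubstituted alkene is product-selective and thermodynamically E-selective (typically >20:1), so C3=C4 is set as E while furan and silyl ether are inert to the ruthenium carbene.

Step 4
Reactants: 9 (2E,5S)-5-[(tert-butyldimethylsilyl)oxy]-5-(furan-3-yl)-2-methylpent-2-enal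
Product: 10 (2E,5S)-5-[(tert-butyldimethylsilyl)oxy]-5-(furan-3-yl)-2-methylpent-2-en-1-ol
Conditions: NaBH4, CeCl3·7H2O, MeOH, 0 °C
Reagents that add atoms: none
Why: Luche reduction gives clean 1,2-reduction of the enal and leaves the alkene geometry and the silyl ether untouched.

Step 5
Reactants: 10 (2E,5S)-5-[(tert-butyldimethylsilyl)oxy]-5-(furan-3-yl)-2-methylpent-2-en-1-ol
Product: 12 {[(1S,3E)-5-bromo-1-(furan-3-yl)-4-methylpent-3-en-1-yl]oxy}(tert-butyl)dimethylsilane (fragment A), via allylic methanesulfonate 11 (not isolated)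
Conditions: MsCl, Et3N, THF, −45 °C; LiBr, THF, 0 °C
Reagents that add atoms: lithium bromide, [Li+].[Br-] (methanesulfonyl chloride, CS(=O)(=O)Cl, ends up only in 11)
Why: Mesylation followed by cold SN2 displacement with bromide converts the primary allylic alcohol without allylic transposition or E/Z leakage, under conditions mild enough for the furyl silyl ether.

**Fragment B**

Step 6
Reactants: 13 geraniol
Product: 14 geranyl bromide
Conditions: PBr3 (0.4 equiv), Et2O, 0 °C
Reagents that add atoms: phosphorus tribromide, BrP(Br)Br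
Why: Classical PBr3 bromination of a primary allylic alcohol runs by SN2 on the phosphite ester at 0 °C and keeps the E alkene.

Step 7
Reactants: 14 geranyl bromide
Product: 15 geranyl phenyl sulfone
Conditions: PhSO2Na, DMF, rt
Reagents that add atoms: sodium benzenesulfinate, [Na+].[O-]S(=O)c1ccccc1
Why: Soft S-alkylation of the sulfinate by the primary allylic bromide (SN2) gives the sulfone with the E alkene retained.

Step 8
Reactants: 15 geranyl phenyl sulfone
Product: 16 (2E,6E)-2,6-dimethyl-8-(phenylsulfonyl)octa-2,6-dien-1-ol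
Conditions: SeO2 (0.3 equiv), t-BuOOH (3 equiv), salicylic acid (0.1 equiv), CH2Cl2, rt; NaBH4, MeOH, 0 °C
Reagents that add atoms: tert-butyl hydroperoxide, CC(C)(C)OO (oxygen passed on through SeO2)
Why: Sharpless catalytic SeO2 allylic oxidation (ene reaction, then [2,3]-sigmatropic shift) picks the electron-rich terminal alkene over the sulfone-deactivated one and oxidises only the (E)-methyl group, which fixes C11=C12 as E, and the borohydride wash returns any over-oxidised enal to 16.

Step 9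
Reactants: 16 (2E,6E)-2,6-dimethyl-8-(phenylsulfonyl)octa-2,6-dien-1-ol
Product: 17 {[(2E,6E)-2,6-dimethyl-8-(phenylsulfonyl)octa-2,6-dien-1-yl]oxy}triethylsilane (fragment B)
Conditions: TESCl, imidazole, CH2Cl2, 0 °C
Reagents that add atoms: chlorotriethylsilane, CC[Si](CC)(CC)Cl
Why: Silylation with the more labile TES group shields the C13 alcohol during the carbanion step and can later be removed beside the secondary TBS ether.

**Union and end game**

Step 10
Reactants: 17 fragment B sulfone; 12 fragment A bromide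
Product: 19 tert-butyl{[(1S,3E,7E,11E)-1-(furan-3-yl)-4,8,12-trimethyl-6-(phenylsulfonyl)-13-[(triethylsilyl)oxy]trideca-3,7,11-trien-1-yl]oxy}dimethylsilane (about 1:1 epimers at C6), via α-lithio sulfone 18 (not isolated)
Conditions: 17 (1.15 equiv), n-BuLi, THF/DMPU, −78 °C; 12, −78 → −30 °C
Reagents that add atoms: none
Why: Alkylation of a sulfone-stabilised allyl anion (Biellmann-type terpene coupling) occurs at the α-carbon by SN2 on the primary allylic bromide, so C5–C6 forms with all three E alkenes intact, and the new sulfone-bearing centre is erased in step 11.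

Step 11
Reactants: 19 coupled sulfone
Product: 20 tert-butyl{[(1S,3E,7E,11E)-1-(furan-3-yl)-4,8,12-trimethyl-13-[(triethylsilyl)oxy]trideca-3,7,11-trien-1-yl]oxy}dimethylsilane
Conditions: PdCl2(dppp) (5 mol %), LiEt3BH (2.5 equiv), THF, 0 °C
Reagents that add atoms: none
Why: Palladium-catalysed hydride desulfonylation, in which zerovalent palladium (formed from PdCl2(dppp) by the hydride) ionises the allylic sulfone to a π-allyl complex and hydride is delivered to the less substituted C6 terminus, leaving C7=C8 in place and E while silyl ethers and furan are inert.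

Step 12
Reactants: 20 bis-silyl ether
Product: 21 (2E,6E,10E,13S)-13-[(tert-butyldimethylsilyl)oxy]-13-(furan-3-yl)-2,6,10-trimethyltrideca-2,6,10-trien-1-ol
Conditions: PPTS (0.1 equiv), MeOH/CH2Cl2, 0 °C
Reagents that add atoms: none
Why: Mild acid-catalysed methanolysis distinguishes the primary TES ether (roughly a hundred times more labile) from the hindered secondary TBS ether, and it is too weak and too cold to ionise the furyl carbinol position.

Step 13
Reactants: 21 C13 allylic alcohol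
Product: 23 {[(1S,3E,7E,11E)-13-bromo-1-(furan-3-yl)-4,8,12-trimethyltrideca-3,7,11-trien-1-yl]oxy}(tert-butyl)dimethylsilane, via allylic methanesulfonate 22 (not isolated)
Conditions: MsCl, Et3N, THF, −45 °C; LiBr, THF, 0 °C
Reagents that add atoms: lithium bromide, [Li+].[Br-] (methanesulfonyl chloride, CS(=O)(=O)Cl, ends up only in 22)
Why: The same mesylation and SN2 bromide displacement as in step 5 gives the primary allylic bromide with the C11=C12 geometry retained.

Step 14
Reactants: 24 3-methylbutanal; 25 propane-1,3-dithiol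
Product: 26 2-(2-methylpropyl)-1,3-dithiane
Conditions: BF3·OEt2 (0.2 equiv), CH2Cl2, 0 °C → rt
Reagents that add atoms: none
Why: Lewis-acid-catalysed thioacetalisation of an unhindered aldehyde is close to quantitative and provides the acyl-anion equivalent for C14–C17.

Step 15
Reactants: 26 2-(2-methylpropyl)-1,3-dithiane; 23 C13 allylic bromide
Product: 28 tert-butyl{[(1S,3E,7E,11E)-1-(furan-3-yl)-4,8,12-trimethyl-13-[2-(2-methylpropyl)-1,3-dithian-2-yl]trideca-3,7,11-trien-1-yl]oxy}dimethylsilane, via 2-lithio-2-(2-methylpropyl)-1,3-dithiane 27 (not isolated)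
Conditions: 26 (2 equiv), n-BuLi, THF, −25 °C, 2 h; 23, −78 → −20 °C
Reagents that add atoms: none
Why: Corey–Seebach umpolung, in which the lithiated dithiane displaces the primary allylic bromide by direct SN2 far faster than it could metalate the furan, forming C13–C14 with the ketone carbon masked and the alkene E.

Step 16
Reactants: 28 dithiane silyl ether
Product: 29 (1S,3E,7E,11E)-1-(furan-3-yl)-4,8,12-trimethyl-13-[2-(2-methylpropyl)-1,3-dithian-2-yl]trideca-3,7,11-trien-1-ol
Conditions: TBAF, THF, 0 °C → rt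
Reagents that add atoms: none
Why: Fluoride desilylation is carried out while C14 is still a thioacetal, so no base-sensitive β,γ-enone is present, and the C–O bond at the stereocentre is never broken.

Step 17
Reactants: 29 dithiane alcohol
Product: 30 (6E,10E,14E,17S)-17-(furan-3-yl)-17-hydroxy-2,6,10,14-tetramethylheptadeca-6,10,14-trien-4-one (target)
Conditions: MeI (15 equiv), CaCO3 (8 equiv), MeCN/THF/H2O, 35 °C, dark
Reagents that add atoms: water, O
Why: Alkylative thioacetal hydrolysis (S-methylation, ring opening to the thionium ion, capture by water) is non-oxidative and is kept neutral by CaCO3, so the furan, the three alkenes and the carbinol survive and C11=C12 does not slip into conjugation.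

**Compound list**
1 | furan-3-carbaldehyde | O=Cc1ccoc1 | starting material
2 | allylmagnesium bromide | C=CC[Mg]Br | starting material
3 | (−)-B-methoxydiisopinocampheylborane | COB([C@@H]1C[C@@H]2C[C@H]([C@H]1C)C2(C)C)[C@@H]1C[C@@H]2C[C@H]([C@H]1C)C2(C)C | starting material
4 | B-allyldiisopinocampheylborane | C=CCB([C@@H]1C[C@@H]2C[C@H]([C@H]1C)C2(C)C)[C@@H]1C[C@@H]2C[C@H]([C@H]1C)C2(C)C | intermediate
5 | (1S)-1-(furan-3-yl)but-3-en-1-yl diisopinocampheylborinate | C=CC[C@H](OB([C@@H]1C[C@@H]2C[C@H]([C@H]1C)C2(C)C)[C@@H]1C[C@@H]2C[C@H]([C@H]1C)C2(C)C)c1ccoc1 | intermediate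
6 | (1S)-1-(furan-3-yl)but-3-en-1-ol | C=CC[C@H](O)c1ccoc1 | intermediate
7 | tert-butyl{[(1S)-1-(furan-3-yl)but-3-en-1-yl]oxy}dimethylsilane | C=CC[C@H](O[Si](C)(C)C(C)(C)C)c1ccoc1 | intermediate
8 | methacrolein | C=C(C)C=O | starting material
9 | (2E,5S)-5-[(tert-butyldimethylsilyl)oxy]-5-(furan-3-yl)-2-methylpent-2-enal | O=C/C(C)=C/C[C@H](O[Si](C)(C)C(C)(C)C)c1ccoc1 | intermediate
10 | (2E,5S)-5-[(tert-butyldimethylsilyl)oxy]-5-(furan-3-yl)-2-methylpent-2-en-1-ol | OC/C(C)=C/C[C@H](O[Si](C)(C)C(C)(C)C)c1ccoc1 | intermediate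
11 | (2E,5S)-5-[(tert-butyldimethylsilyl)oxy]-5-(furan-3-yl)-2-methylpent-2-en-1-yl methanesulfonate | CS(=O)(=O)OC/C(C)=C/C[C@H](O[Si](C)(C)C(C)(C)C)c1ccoc1 | intermediate
12 | {[(1S,3E)-5-bromo-1-(furan-3-yl)-4-methylpent-3-en-1-yl]oxy}(tert-butyl)dimethylsilane | BrC/C(C)=C/C[C@H](O[Si](C)(C)C(C)(C)C)c1ccoc1 | intermediate
13 | geraniol, (2E)-3,7-dimethylocta-2,6-dien-1-ol | CC(C)=CCC/C(C)=C/CO | starting material
14 | geranyl bromide, (2E)-1-bromo-3,7-dimethylocta-2,6-diene | CC(C)=CCC/C(C)=C/CBr | intermediate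
15 | geranyl phenyl sulfone, {[(2E)-3,7-dimethylocta-2,6-dien-1-yl]sulfonyl}benzene | CC(C)=CCC/C(C)=C/CS(=O)(=O)c1ccccc1 | intermediate
16 | (2E,6E)-2,6-dimethyl-8-(phenylsulfonyl)octa-2,6-dien-1-ol | OC/C(C)=C/CC/C(C)=C/CS(=O)(=O)c1ccccc1 | intermediate
17 | {[(2E,6E)-2,6-dimethyl-8-(phenylsulfonyl)octa-2,6-dien-1-yl]oxy}triethylsilane | CC[Si](CC)(CC)OC/C(C)=C/CC/C(C)=C/CS(=O)(=O)c1ccccc1 | intermediate
18 | α-lithio derivative of 17 | CC[Si](CC)(CC)OC/C(C)=C/CC/C(C)=C/C([Li])S(=O)(=O)c1ccccc1 | intermediate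
19 | C6-phenylsulfonyl coupled triene (C6 epimers) | CC[Si](CC)(CC)OC/C(C)=C/CC/C(C)=C/C(C/C(C)=C/C[C@H](O[Si](C)(C)C(C)(C)C)c1ccoc1)S(=O)(=O)c1ccccc1 | intermediate
20 | C1-OTBS, C13-OTES triene | CC[Si](CC)(CC)OC/C(C)=C/CC/C(C)=C/CC/C(C)=C/C[C@H](O[Si](C)(C)C(C)(C)C)c1ccoc1 | intermediate
21 | (2E,6E,10E,13S)-13-[(tert-butyldimethylsilyl)oxy]-13-(furan-3-yl)-2,6,10-trimethyltrideca-2,6,10-trien-1-ol | OC/C(C)=C/CC/C(C)=C/CC/C(C)=C/C[C@H](O[Si](C)(C)C(C)(C)C)c1ccoc1 | intermediate
22 | methanesulfonate of 21 | CS(=O)(=O)OC/C(C)=C/CC/C(C)=C/CC/C(C)=C/C[C@H](O[Si](C)(C)C(C)(C)C)c1ccoc1 | intermediate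
23 | {[(1S,3E,7E,11E)-13-bromo-1-(furan-3-yl)-4,8,12-trimethyltrideca-3,7,11-trien-1-yl]oxy}(tert-butyl)dimethylsilane | BrC/C(C)=C/CC/C(C)=C/CC/C(C)=C/C[C@H](O[Si](C)(C)C(C)(C)C)c1ccoc1 | intermediate
24 | 3-methylbutanal (isovaleraldehyde) | CC(C)CC=O | starting material
25 | propane-1,3-dithiol | SCCCS | starting material
26 | 2-(2-methylpropyl)-1,3-dithiane | CC(C)CC1SCCCS1 | intermediate
27 | 2-lithio-2-(2-methylpropyl)-1,3-dithiane | [Li]C1(CC(C)C)SCCCS1 | intermediate
28 | C14 dithiane, C1-OTBS triene | CC(C)CC1(C/C(C)=C/CC/C(C)=C/CC/C(C)=C/C[C@H](O[Si](C)(C)C(C)(C)C)c2ccoc2)SCCCS1 | intermediate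
29 | (1S,3E,7E,11E)-1-(furan-3-yl)-4,8,12-trimethyl-13-[2-(2-methylpropyl)-1,3-dithian-2-yl]trideca-3,7,11-trien-1-ol | CC(C)CC1(C/C(C)=C/CC/C(C)=C/CC/C(C)=C/C[C@H](O)c2ccoc2)SCCCS1 | intermediate
30 | (6E,10E,14E,17S)-17-(furan-3-yl)-17-hydroxy-2,6,10,14-tetramethylheptadeca-6,10,14-trien-4-one | C/C(=C\CC/C(C)=C/C[C@H](O)c1ccoc1)CC/C=C(\C)CC(=O)CC(C)C | target

**Totals**
- Total step count: 17.
- Longest linear sequence: 12 (steps 1–5, 10–13, 15–17).

**Three steps most likely to fail**

**Step 3** (cross-metathesis). The risk is slow turnover, or 7 being tied up as its homodimer. The fallback sets out from 7 and comes back at 10, building C3=C4 by carbonyl olefination instead.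
- Dihydroxylate the terminal alkene (OsO4 cat., NMO, acetone/H2O, 0 °C) to (4S)-4-[(tert-butyldimethylsilyl)oxy]-4-(furan-3-yl)butane-1,2-diol F1.
- Cleave it with NaIO4 (THF/H2O) to (3S)-3-[(tert-butyldimethylsilyl)oxy]-3-(furan-3-yl)propanal F2.
- Treat this with the stabilised ylide Ph3P=C(CH3)CO2Et (CH2Cl2, rt, E >95:5) to give ethyl (2E,5S)-5-[(tert-butyldimethylsilyl)oxy]-5-(furan-3-yl)-2-methylpent-2-enoate F3.
- Reduce with DIBAL-H (CH2Cl2, −78 °C) to 10.

**Step 8** (SeO2 oxidation). The risk is a moderate yield, over-oxidation and selenium residues. The fallback sets out from 15 and comes back at 16, rebuilding the terminus by degradation and Wittig olefination.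
- mCPBA (1.0 equiv, CH2Cl2, 0 °C) epoxidises only the electron-rich terminal alkene to 2,2-dimethyl-3-[(3E)-3-methyl-5-(phenylsulfonyl)pent-3-en-1-yl]oxirane F4.
- H5IO6 (THF/H2O, 0 °C) opens it to (6E)-2,6-dimethyl-8-(phenylsulfonyl)oct-6-ene-2,3-diol F5, which is cleaved in the same flask to (4E)-4-methyl-6-(phenylsulfonyl)hex-4-enal F6.
- Ph3P=C(CH3)CO2Et gives ethyl (2E,6E)-2,6-dimethyl-8-(phenylsulfonyl)octa-2,6-dienoate F7.
- DIBAL-H (CH2Cl2, −78 °C) gives 16.

**Step 17** (late thioacetal hydrolysis). The risk is a slow reaction at the hindered dithiane, or migration of C11=C12 into conjugation. The fallback sets out from 21 (through its mesylate 22) and comes back at 30, so no thioacetal is ever made.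
- LiCl in place of LiBr gives {[(1S,3E,7E,11E)-13-chloro-1-(furan-3-yl)-4,8,12-trimethyltrideca-3,7,11-trien-1-yl]oxy}(tert-butyl)dimethylsilane F8.
- Activated barium metal (BaI2 + 2 lithium biphenylide, THF) at −78 °C converts it into the allylbarium chloride F9.
- F9 adds to 3-methylbutanal 24 at its α-carbon with retention of the E geometry (α-selective carbonyl allylation). The product is (6E,10E,14E,17S)-17-[(tert-butyldimethylsilyl)oxy]-17-(furan-3-yl)-2,6,10,14-tetramethylheptadeca-6,10,14-trien-4-ol F10, obtained as C4 epimers, which does not matter here.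
- Dess–Martin periodinane/NaHCO3 (CH2Cl2, 0 °C) oxidises it without isomerisation to (6E,10E,14E,17S)-17-[(tert-butyldimethylsilyl)oxy]-17-(furan-3-yl)-2,6,10,14-tetramethylheptadeca-6,10,14-trien-4-one F11.
- Non-basic Et3N·3HF (MeCN/THF, rt) removes the silyl group to give 30.

**Further compounds**
F1 | step 3 | (4S)-4-[(tert-butyldimethylsilyl)oxy]-4-(furan-3-yl)butane-1,2-diol (C2 epimers) | OCC(O)C[C@H](O[Si](C)(C)C(C)(C)C)c1ccoc1
F2 | step 3 | (3S)-3-[(tert-butyldimethylsilyl)oxy]-3-(furan-3-yl)propanal | O=CC[C@H](O[Si](C)(C)C(C)(C)C)c1ccoc1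
F3 | step 3 | ethyl (2E,5S)-5-[(tert-butyldimethylsilyl)oxy]-5-(furan-3-yl)-2-methylpent-2-enoate | CCOC(=O)/C(C)=C/C[C@H](O[Si](C)(C)C(C)(C)C)c1ccoc1
F4 | step 8 | 2,2-dimethyl-3-[(3E)-3-methyl-5-(phenylsulfonyl)pent-3-en-1-yl]oxirane (racemic) | CC1(C)OC1CC/C(C)=C/CS(=O)(=O)c1ccccc1
F5 | step 8 | (6E)-2,6-dimethyl-8-(phenylsulfonyl)oct-6-ene-2,3-diol (racemic) | CC(C)(O)C(O)CC/C(C)=C/CS(=O)(=O)c1ccccc1
F6 | step 8 | (4E)-4-methyl-6-(phenylsulfonyl)hex-4-enal | O=CCC/C(C)=C/CS(=O)(=O)c1ccccc1
F7 | step 8 | ethyl (2E,6E)-2,6-dimethyl-8-(phenylsulfonyl)octa-2,6-dienoate | CCOC(=O)/C(C)=C/CC/C(C)=C/CS(=O)(=O)c1ccccc1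
F8 | step 17 | {[(1S,3E,7E,11E)-13-chloro-1-(furan-3-yl)-4,8,12-trimethyltrideca-3,7,11-trien-1-yl]oxy}(tert-butyl)dimethylsilane | ClC/C(C)=C/CC/C(C)=C/CC/C(C)=C/C[C@H](O[Si](C)(C)C(C)(C)C)c1ccoc1
F9 | step 17 | allylbarium chloride derived from F8 | Cl[Ba]C/C(C)=C/CC/C(C)=C/CC/C(C)=C/C[C@H](O[Si](C)(C)C(C)(C)C)c1ccoc1
F10 | step 17 | (6E,10E,14E,17S)-17-[(tert-butyldimethylsilyl)oxy]-17-(furan-3-yl)-2,6,10,14-tetramethylheptadeca-6,10,14-trien-4-ol (C4 epimers) | CC(C)CC(O)C/C(C)=C/CC/C(C)=C/CC/C(C)=C/C[C@H](O[Si](C)(C)C(C)(C)C)c1ccoc1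
F11 | step 17 | (6E,10E,14E,17S)-17-[(tert-butyldimethylsilyl)oxy]-17-(furan-3-yl)-2,6,10,14-tetramethylheptadeca-6,10,14-trien-4-one | CC(C)CC(=O)C/C(C)=C/CC/C(C)=C/CC/C(C)=C/C[C@H](O[Si](C)(C)C(C)(C)C)c1ccoc1
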